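**Retrosynthetic overview** (plakortolide numbering: C1 lactone C=O, C2 lactone CH2, C3 CH–O2, C4 C(Me)–O(lactone), C5 CH2, C6 C(Me)(chain)–O1; dioxane ring = O1–O2–C3–C4–C5–C6)
1. The last bond made is C2–C3 of the γ-lactone ring: the lactone comes from a monocyclic 3-methoxy-1,2-dioxane that carries an O-acetyl group on the C4 oxygen, used as a mixture of C3 epimers; the phenol silyl ether is removed afterwards.
2. Enabling feature: C3 is the dioxane carbon bonded to peroxide oxygen O2, so it can be held as a peroxy-acetal and ionised to a 1,2-dioxan-3-ylium ion; the lactone oxygen sits on the adjacent C4, so the CH3 of its acetate (future C2) is placed for a five-membered closure.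
3. C6–C7 is cut by the same logic: a C6 methyl peroxy-ketal plus allylsilane sets the quaternary C6 under control of C4; cross-metathesis and diimide then finish the 9-arylnonyl chain.
4. The 1,2-dioxane ring (a double peroxy-acetal of a 1,4-keto aldehyde) is formed first, by ozonolysis in methanol of (S)-2-hydroxy-2,4-dimethylpent-4-enal, made from (R)-2-methylglycidol and isopropenyl Grignard reagent.
5. Ring order: 1,2-dioxane (step 4), then γ-lactone (step 9).

Key step: step 9

Remark: (R)-2-methylglycidol is taken as a commercial compound; it is also the Sharpless epoxidation product of 2-methylprop-2-en-1-ol.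

**Route**

Step 1
Reactants: 1 8-bromooct-1-ene; 2 (4-bromophenoxy)(tert-butyl)dimethylsilane
Product: 4 tert-butyl(dimethyl)[4-(oct-7-en-1-yl)phenoxy]silane, via Grignard reagent 3 (not isolated)
Conditions: 1, Mg, THF, 40 °C; then 2, PdCl2(dppf) (2 mol %), THF, 60 °C
Reagents that add atoms: none
Why: Kumada coupling of a primary alkyl Grignard reagent with an aryl bromide, in which the wide-bite-angle dppf ligand suppresses β-hydride elimination and the aryl silyl ether and terminal alkene are inert; no stereocentre is involved.

Step 2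
Reactants: 5 (R)-2-methylglycidol, [(2R)-2-methyloxiran-2-yl]methanol; 6 isopropenylmagnesium bromide
Product: 7 (2S)-2,4-dimethylpent-4-ene-1,2-diol
Conditions: 6 (3 equiv), CuI (10 mol %), THF, −40 → 0 °C; aq. NH4Cl
Reagents that add atoms: none
Why: CuI-catalysed SN2 opening of the epoxide by the alkenyl Grignard reagent at the unhindered CH2 (one equivalent of 6 is spent on the hydroxyl proton), so the quaternary carbinol centre of 5 is carried over untouched as C4 and its descriptor changes from R to S only through the priority rules.

Step 3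
Reactants: 7 (2S)-2,4-dimethylpent-4-ene-1,2-diol
Product: 8 (2S)-2-hydroxy-2,4-dimethylpent-4-enal
Conditions: (COCl)2, DMSO, CH2Cl2, −78 °C; Et3N, −78 → 0 °C; used crude
Reagents that add atoms: none
Why: Swern oxidation takes the primary alcohol to the aldehyde while the tertiary alcohol cannot be oxidised and the quaternary α-carbon cannot epimerise.

Step 4
Reactants: 8 (2S)-2-hydroxy-2,4-dimethylpent-4-enal
Product: 11 (4S)-3,6-dimethoxy-4,6-dimethyl-1,2-dioxan-4-ol (epimers at C3 and C6), via hydroperoxy ketal aldehyde 9 (not isolated), via peroxy hemiacetal 10 (not isolated)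
Conditions: O3, CH2Cl2/MeOH (3:1), −78 °C; N2 purge; then PPTS (cat.), MeOH, 0 °C → rt; concentrate
Reagents that add atoms: ozone O=[O+][O-]; methanol CO
Why: Ozonolysis of a 1,1-disubstituted alkene in methanol is known to cleave the primary ozonide to formaldehyde and the ketone O-oxide, which methanol traps as the methoxy hydroperoxide 9; its OOH group adds to the aldehyde to close the six-membered peroxy hemiacetal 10, and acid-catalysed exchange in methanol should give the double peroxy-acetal 11, whose two new centres (C3, C6) are left uncontrolled on purpose because both are erased later.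

Step 5
Reactants: 11 (4S)-3,6-dimethoxy-4,6-dimethyl-1,2-dioxan-4-ol; 12 allyltrimethylsilane
Product: 15 (4S,6R)-6-allyl-3-methoxy-4,6-dimethyl-1,2-dioxan-4-ol (C3 epimers), via silyl ether 13 (not isolated), via allylated silyl ether 14 (not isolated)
Conditions: 12 (4 equiv), TMSOTf (0.2 equiv), CH2Cl2, −78 → −40 °C; then K2CO3, MeOH, 0 °C
Reagents that add atoms: none
Why: Sakurai-type allylation of a ketone-derived peroxy-ketal through the peroxycarbenium ion at C6, a known reaction of 3-alkoxy-1,2-dioxanes; the hydroxyl is first silylated in the flask by 12 (propene is lost), the C6 ketal ionises far more readily than the C3 acetal next to the oxygenated quaternary C4, and axial attack on the half-chair cation that holds the C4 siloxy group pseudo-axial and the C4 methyl pseudo-equatorial should place allyl cis to the C4 oxygen, which is the 6R configuration.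

Step 6
Reactants: 15 (4S,6R)-6-allyl-3-methoxy-4,6-dimethyl-1,2-dioxan-4-ol; 4 tert-butyl(dimethyl)[4-(oct-7-en-1-yl)phenoxy]silane
Product: 16 (4S,6R)-6-{9-[4-(tert-butyldimethylsilyloxy)phenyl]non-2-en-1-yl}-3-methoxy-4,6-dimethyl-1,2-dioxan-4-ol (E/Z mixture, C3 epimers)
Conditions: 4 (3 equiv), second-generation Grubbs catalyst RuCl2(=CHPh)(H2IMes)(PCy3) (5 mol %), CH2Cl2, 40 °C
Reagents that add atoms: none
Why: Olefin cross-metathesis between the hindered allyl group, which is slow to homodimerise, and an excess of terminal alkene 4; ruthenium carbenes tolerate dialkyl peroxides, tertiary alcohols and silyl ethers, and the alkene geometry does not matter.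

Step 7
Reactants: 16 (the non-2-enyl dioxanol)
Product: 17 (4S,6R)-6-{9-[4-(tert-butyldimethylsilyloxy)phenyl]nonyl}-3-methoxy-4,6-dimethyl-1,2-dioxan-4-ol (C3 epimers)
Conditions: 2-nitrobenzenesulfonyl hydrazide, Et3N, CH2Cl2, rt
Reagents that add atoms: none
Why: Diimide generated from the sulfonyl hydrazide reduces the disubstituted C=C bond by concerted syn hydrogen transfer and leaves the O–O bond, the acetal and the aryl silyl ether untouched, which catalytic hydrogenation would not guarantee.

Step 8
Reactants: 17 (the nonyl dioxanol)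
Product: 18 (4S,6R)-6-{9-[4-(tert-butyldimethylsilyloxy)phenyl]nonyl}-3-methoxy-4,6-dimethyl-1,2-dioxan-4-yl acetate (C3 epimers)
Conditions: Ac2O, DMAP, Et3N, CH2Cl2, rt
Reagents that add atoms: acetic anhydride CC(=O)OC(C)=O
Why: DMAP-catalysed acylation of the tertiary alcohol places on the C4 oxygen the two carbons that become C1 and C2 of the lactone; no stereocentre is affected.

Step 9
Reactants: 18 (the C4 acetate, both C3 epimers)
Product: 21 O-tert-butyldimethylsilyl plakortolide F, via acetoxonium triflate 19 (not isolated), via ketene acetal 20 (not isolated)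
Conditions: TMSOTf (2.2 equiv), i-Pr2NEt (1.2 equiv), CH2Cl2, −78 → −30 °C; pH 7 buffer
Reagents that add atoms: none
Why: Proposed new method: TMSOTf removes the C3 methoxy group of either epimer, and the resulting 1,2-dioxan-3-ylium (peroxycarbenium) ion, stabilised by the lone pair of ring oxygen O2, is captured by the carbonyl oxygen of the neighbouring C4 acetate to give the cis-fused acetoxonium ion 19; i-Pr2NEt deprotonates its methyl group to the cyclic ketene acetal 20, and Lewis-acid heterolysis of the C3–O bond of 20 returns the peroxycarbenium ion paired with the silyl ketene acetal of the C4 acetate, which recombine at carbon to form C2–C3. The closest known reactions are the Lewis-acid addition of silyl ketene acetals to 3-alkoxy-1,2-dioxanes (intermolecular peroxycarbenium Mukaiyama reaction), the one-flask TMSOTf/amine enol-silane formation and acetal addition, and the Petasis–Ferrier type O-to-C rearrangement of cyclic enol acetals. The γ-lactone closes by 5-exo-trig attack on the C3=O2 cation with the enol double bond inside the new ring (5-enolendo-exo-trig), which from 20 is a 1,3 O-to-C shift with retention of ring size. The new stereocentre C3 is fixed by the tether: the nucleophilic carbon hangs from the C4 oxygen, so only the cis-fused lactone (3S) can form whatever the configuration of C3 in 18, which makes the step stereoconvergent. The step needs ionisation at C3 and not at the quaternary C6–O1 bond, and C-attack and not O-return; the acetal leaving group with the O2 lone pair should secure the first, and the energy gained on forming the ester C=O the second.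

Step 10
Reactants: 21 O-tert-butyldimethylsilyl plakortolide F
Product: 22 plakortolide F
Conditions: HF·pyridine, THF/pyridine, 0 °C → rt
Reagents that add atoms: none
Why: Fluoride cleavage of the aryl silyl ether under non-basic conditions avoids enolisation of the lactone and β-elimination of the peroxide; no stereocentre is touched.

**Compound list**
1 | 8-bromooct-1-ene | C=CCCCCCCBr | starting material
2 | (4-bromophenoxy)(tert-butyl)dimethylsilane | CC(C)(C)[Si](C)(C)Oc1ccc(Br)cc1 | starting material
3 | oct-7-en-1-ylmagnesium bromide (not isolated) | C=CCCCCCC[Mg]Br | intermediate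
4 | tert-butyl(dimethyl)[4-(oct-7-en-1-yl)phenoxy]silane | C=CCCCCCCc1ccc(O[Si](C)(C)C(C)(C)C)cc1 | intermediate
5 | (R)-2-methylglycidol, [(2R)-2-methyloxiran-2-yl]methanol | OC[C@]1(C)CO1 | starting material
6 | isopropenylmagnesium bromide | CC(=C)[Mg]Br | starting material
7 | (2S)-2,4-dimethylpent-4-ene-1,2-diol | C=C(C)C[C@](C)(O)CO | intermediate
8 | (2S)-2-hydroxy-2,4-dimethylpent-4-enal | C=C(C)C[C@](C)(O)C=O | intermediate
9 | (2S)-4-hydroperoxy-2-hydroxy-4-methoxy-2-methylpentanal, both C4 epimers (not isolated) | COC(C)(OO)C[C@](C)(O)C=O | intermediate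
10 | (4S)-6-methoxy-4,6-dimethyl-1,2-dioxane-3,4-diol, epimers at C3 and C6 (not isolated) | COC1(C)C[C@](C)(O)C(O)OO1 | intermediate
11 | (4S)-3,6-dimethoxy-4,6-dimethyl-1,2-dioxan-4-ol, epimers at C3 and C6 | COC1(C)C[C@](C)(O)C(OC)OO1 | intermediate
12 | allyltrimethylsilane | C=CC[Si](C)(C)C | starting material
13 | (4S)-3,6-dimethoxy-4,6-dimethyl-4-(trimethylsilyloxy)-1,2-dioxane (not isolated) | COC1(C)C[C@](C)(O[Si](C)(C)C)C(OC)OO1 | intermediate
14 | (4S,6R)-6-allyl-3-methoxy-4,6-dimethyl-4-(trimethylsilyloxy)-1,2-dioxane, C3 epimers (not isolated) | C[C@@]1(CC=C)C[C@](C)(O[Si](C)(C)C)C(OC)OO1 | intermediate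
15 | (4S,6R)-6-allyl-3-methoxy-4,6-dimethyl-1,2-dioxan-4-ol, C3 epimers | C[C@@]1(CC=C)C[C@](C)(O)C(OC)OO1 | intermediate
16 | (4S,6R)-6-{9-[4-(tert-butyldimethylsilyloxy)phenyl]non-2-en-1-yl}-3-methoxy-4,6-dimethyl-1,2-dioxan-4-ol, E/Z and C3 epimers | C[C@@]1(CC=CCCCCCCc2ccc(O[Si](C)(C)C(C)(C)C)cc2)C[C@](C)(O)C(OC)OO1 | intermediate
17 | (4S,6R)-6-{9-[4-(tert-butyldimethylsilyloxy)phenyl]nonyl}-3-methoxy-4,6-dimethyl-1,2-dioxan-4-ol, C3 epimers | C[C@@]1(CCCCCCCCCc2ccc(O[Si](C)(C)C(C)(C)C)cc2)C[C@](C)(O)C(OC)OO1 | intermediate
18 | (4S,6R)-6-{9-[4-(tert-butyldimethylsilyloxy)phenyl]nonyl}-3-methoxy-4,6-dimethyl-1,2-dioxan-4-yl acetate, C3 epimers | C[C@@]1(CCCCCCCCCc2ccc(O[Si](C)(C)C(C)(C)C)cc2)C[C@](C)(OC(C)=O)C(OC)OO1 | intermediate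
19 | cis-fused 2-methyl-1,3-dioxolan-2-ylium ion spanning O–C3 and O–C4 of the dioxane, triflate salt (not isolated) | C[C@@]1(CCCCCCCCCc2ccc(O[Si](C)(C)C(C)(C)C)cc2)C[C@]2(C)[O+]=C(C)O[C@@H]2OO1.[O-]S(=O)(=O)C(F)(F)F | intermediate
20 | cis-fused 2-methylene-1,3-dioxolane (cyclic ketene acetal) spanning O–C3 and O–C4 of the dioxane (not isolated) | C[C@@]1(CCCCCCCCCc2ccc(O[Si](C)(C)C(C)(C)C)cc2)C[C@]2(C)OC(=C)O[C@@H]2OO1 | intermediate
21 | O-tert-butyldimethylsilyl plakortolide F, (3S,4S,6R) cis-fused peroxy-lactone | C[C@@]1(CCCCCCCCCc2ccc(O[Si](C)(C)C(C)(C)C)cc2)C[C@]2(C)OC(=O)C[C@@H]2OO1 | intermediate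
22 | plakortolide F | C[C@@]1(CCCCCCCCCc2ccc(O)cc2)C[C@]2(C)OC(=O)C[C@@H]2OO1 | target

**Step count**
Total steps: 10. Longest linear sequence: 9 steps (steps 2 to 10, from 5 to 22).

**Steps most likely to fail, with fallbacks**

Step 9 (Proposed new method). The acetoxonium ion may persist and return an ortho ester or a C3-hydroxy acetate on work-up instead of losing a proton. Recombination at carbon may be slower than fragmentation of the peroxycarbenium ion. The product lactone may be enolised by the silyl triflate/amine pair and lose the peroxide by β-elimination. The fallback uses known chemistry and makes C2–C3 intermolecularly. It sets out from 17: TiCl4-mediated addition of commercial 1-(tert-butyldimethylsilyloxy)-1-methoxyethene (C=C(OC)O[Si](C)(C)C(C)(C)C) to the C3 peroxy-acetal in CH2Cl2 at −78 °C should give methyl 2-[(3S,4S,6R)-6-{9-[4-(tert-butyldimethylsilyloxy)phenyl]nonyl}-4-hydroxy-4,6-dimethyl-1,2-dioxan-3-yl]acetate F1. Attack is expected cis to the C4 oxygen and trans to the C4 methyl. PPTS in CH2Cl2 at 40 °C should then lactonise the cis hydroxy ester (the trans adduct cannot close), and the route is rejoined at 21.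

Step 5. The allyl group may enter with poor facial selectivity at C6, because the pseudo-axial C4 siloxy group both directs and hinders the attack. The C3 acetal may also ionise in competition. The fallback delivers the allyl group from a temporary silicon tether on the C4 oxygen. It sets out from 11: allyl(chloro)dimethylsilane and imidazole in DMF should give (4S)-4-[allyl(dimethyl)silyloxy]-3,6-dimethoxy-4,6-dimethyl-1,2-dioxane F2. Catalytic TMSOTf in dilute CH2Cl2 at −78 °C should ionise C6, and the tethered allylsilane can only reach the face of C6 that carries the C4 oxygen. This gives (4S,6R)-6-allyl-3-methoxy-4-[methoxy(dimethyl)silyloxy]-4,6-dimethyl-1,2-dioxane F3, in which the methoxy group lost from C6 ends on silicon. K2CO3 in MeOH added to the same flask cleaves the silyl ether, and the route is rejoined at 15.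

Step 4. The carbonyl oxide may be captured within the molecule by the free aldehyde (bridged ozonide) instead of by methanol. Hydrogen peroxide may be lost from the hydroperoxy ketal during the acid exchange. The fallback takes the peroxide from H2O2 instead of from ozone. It sets out from 8: ozonolysis in CH2Cl2 at −78 °C with Me2S work-up should give (2S)-2-hydroxy-2-methyl-4-oxopentanal F4. Treatment with H2O2 (50 % aq.) and catalytic TsOH in MeOH, the known conversion of 1,4-dicarbonyl compounds into 3,6-dialkoxy-1,2-dioxanes, should then give the double peroxy-acetal, and the route is rejoined at 11.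

**Further compounds**
F1 | step 9 | methyl 2-[(3S,4S,6R)-6-{9-[4-(tert-butyldimethylsilyloxy)phenyl]nonyl}-4-hydroxy-4,6-dimethyl-1,2-dioxan-3-yl]acetate | C[C@@]1(CCCCCCCCCc2ccc(O[Si](C)(C)C(C)(C)C)cc2)C[C@](C)(O)[C@H](CC(=O)OC)OO1
F2 | step 5 | (4S)-4-[allyl(dimethyl)silyloxy]-3,6-dimethoxy-4,6-dimethyl-1,2-dioxane | COC1(C)C[C@](C)(O[Si](C)(C)CC=C)C(OC)OO1
F3 | step 5 | (4S,6R)-6-allyl-3-methoxy-4-[methoxy(dimethyl)silyloxy]-4,6-dimethyl-1,2-dioxane | C[C@@]1(CC=C)C[C@](C)(O[Si](C)(C)OC)C(OC)OO1
F4 | step 4 | (2S)-2-hydroxy-2-methyl-4-oxopentanal | CC(=O)C[C@](C)(O)C=O
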